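**Plan**
Retrosynthesis: ring D (C8–C15(=O)–C16–C13–C14) is a β-ketol whose C8 is also the α-carbon of the lactone carbonyl C7. Retro-aldol (C13–C16) and an oxidative enolate disconnection (C8–C14) therefore open rings D and C together, giving a spiro-lactone with a C8 propanoyl group and a C9 3-oxobutyl chain.
Further cuts: C8–C15 (Claisen-type acylation), lactone C7–O (oxidative lactonization), C9–C10 (Michael addition to an enal), C2=C3 (dehydrogenation), C10–C20 (formylation), C5–H (conjugate reduction), C5–C6 (carbonyl transposition).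
Forward order: ring A ketone carrying C6 and C20 → C9–C10 bond → spiro δ-lactone → ring A enone → C8 acyl group → rings C and D in one pot → removal of the MOM group.
Stereochemistry: C5 from catalytic asymmetric hydride addition; C10 from attack anti to the C5 side chain; C9 from the chiral amine catalyst; C8 from the tether at C9 (cis annulation); C13 from the bridge; C16 from the (Z)-enolate in the aldol closure.

Key step: step 11

Remark: C1–C20 are the ent-kaurane locants of the target (ring A: C1–C5, C10; δ-lactone: C7, C8, C9, C10, C20, O; ring C: C8, C9, C11–C14; ring D: C8, C13–C16; C17 is the methyl on C16, C6 the hydroxymethyl on C5). C8 of the acylated lactones is an epimer/enol mixture that is reset in the key step.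

**Route**

Step 1
Reactants: 1 hex-5-en-2-one; 2 ethane-1,2-diol
Product: 3 2-(but-3-en-1-yl)-2-methyl-1,3-dioxolane
Conditions: TsOH·H2O (cat.), toluene, reflux, Dean–Stark trap
Reagents that add atoms: ethane-1,2-diol (2), OCCO
Why: Acid-catalysed ketalization with azeotropic removal of water masks the future C13 ketone as a dioxolane that is inert to the hydride, enolate and oxidation steps ahead.

Step 2
Reactants: 3 2-(but-3-en-1-yl)-2-methyl-1,3-dioxolane; 4 (E)-but-2-enal
Product: 5 (E)-5-(2-methyl-1,3-dioxolan-2-yl)pent-2-enal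
Conditions: second-generation Hoveyda–Grubbs catalyst RuCl2(H2IMes)(=CH-C6H4-2-OiPr) (3 mol %), 4 (5 equiv), CH2Cl2, 40 °C
Reagents that add atoms: (E)-but-2-enal (4), C/C=C/C=O
Why: Olefin cross-metathesis of a terminal alkene with excess crotonaldehyde gives the conjugated (E)-enal under thermodynamic control, with propene as the volatile co-product.

Step 3
Reactants: 6 4,4-dimethylcyclohexane-1,3-dione; 7 ethanol
Product: 8 3-ethoxy-6,6-dimethylcyclohex-2-en-1-one
Conditions: TsOH·H2O (cat.), toluene, reflux, Dean–Stark trap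
Reagents that add atoms: ethanol (7), CCO
Why: Acid-catalysed enol etherification of the 1,3-dione occurs at the carbonyl remote from the gem-dimethyl group, so that the remaining carbonyl is the one next to the quaternary carbon.

Step 4
Reactants: 8 3-ethoxy-6,6-dimethylcyclohex-2-en-1-one; 9 tributyl[(methoxymethoxy)methyl]stannane
Product: 11 3-[(methoxymethoxy)methyl]-4,4-dimethylcyclohex-2-en-1-one, via carbinol adduct 10 (not isolated)
Conditions: 9, n-BuLi, THF, −78 °C; then 8, −78 → 0 °C; then 1 M aq. HCl, rt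
Reagents that add atoms: tributyl[(methoxymethoxy)methyl]stannane (9), CCCC[Sn](CCCC)(CCCC)COCOC; water, O
Why: Stork–Danheiser alkylative carbonyl transposition, in which the α-alkoxymethyllithium made by tin–lithium exchange adds 1,2 to the vinylogous ester and aqueous acid then hydrolyses the enol ether and dehydrates the carbinol to the 3-substituted enone.

Step 5
Reactants: 11 3-[(methoxymethoxy)methyl]-4,4-dimethylcyclohex-2-en-1-one; 12 2,2,2-trifluoroethyl formate
Product: 14 (3R)-2-(hydroxymethylidene)-3-[(methoxymethoxy)methyl]-4,4-dimethylcyclohexan-1-one, via enol silane 13 (not isolated)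
Conditions: Cu(OAc)2·H2O (3 mol %), (R)-DTBM-SEGPHOS (3 mol %), (EtO)2MeSiH (1.1 equiv), toluene, 0 °C → rt; then MeLi, THF, 0 °C; then 12, −78 °C; aq. NH4Cl
Reagents that add atoms: 2,2,2-trifluoroethyl formate (12), O=COCC(F)(F)F
Why: Copper hydride asymmetric conjugate reduction delivers hydride to the Re face of C3 of the enone (the sense expected for the (R)-ligand by analogy with 3-alkylcyclohexenones), which sets C5, and gives the enol silane regiospecifically at C10, so that its lithium enolate (from MeLi) undergoes Claisen-type C-formylation only at C10.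

Step 6
Reactants: 14 (3R)-2-(hydroxymethylidene)-3-[(methoxymethoxy)methyl]-4,4-dimethylcyclohexan-1-one; 5 (E)-5-(2-methyl-1,3-dioxolan-2-yl)pent-2-enal
Product: 16 (2S,3R)-2-(hydroxymethyl)-2-[(3R)-1-hydroxy-5-(2-methyl-1,3-dioxolan-2-yl)pentan-3-yl]-3-[(methoxymethoxy)methyl]-4,4-dimethylcyclohexan-1-one, via dialdehyde 15 (not isolated)
Conditions: (S)-2-[diphenyl(trimethylsilyloxy)methyl]pyrrolidine (20 mol %), PhCO2H (20 mol %), toluene, 0 °C → rt; then MeOH, NaBH4, −78 °C
Reagents that add atoms: (E)-5-(2-methyl-1,3-dioxolan-2-yl)pent-2-enal (5), CC1(CC/C=C/C=O)OCCO1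
Why: Iminium-catalysed Michael addition of the acidic hydroxymethylene ketone (diarylprolinol silyl ether catalysis) followed by borohydride reduction of both aldehydes in the flask; the (S)-catalyst shields the Si face of C9 of the (E)-iminium so that C10 adds to the Re face (sets C9), and the enol is attacked anti to the pseudo-axial C5 side chain (sets quaternary C10 with C20 cis to C6).

Step 7
Reactants: 16 (2S,3R)-2-(hydroxymethyl)-2-[(3R)-1-hydroxy-5-(2-methyl-1,3-dioxolan-2-yl)pentan-3-yl]-3-[(methoxymethoxy)methyl]-4,4-dimethylcyclohexan-1-one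
Product: 18 (5R,6S,11R)-11-[(methoxymethoxy)methyl]-10,10-dimethyl-5-[2-(2-methyl-1,3-dioxolan-2-yl)ethyl]-2-oxaspiro[5.5]undecane-3,7-dione, via lactol 17 (not isolated)
Conditions: TEMPO (0.2 equiv), PhI(OAc)2 (2.5 equiv), CH2Cl2, rt
Reagents that add atoms: none
Why: Oxidative lactonization of a 1,5-diol, in which the oxoammonium salt oxidizes the unhindered C7 hydroxyl faster than the neopentyl C20 hydroxyl and the resulting hydroxy aldehyde closes to lactol 17, which is oxidized to the δ-lactone while the hindered ketone is untouched.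

Step 8
Reactants: 18 (5R,6S,11R)-11-[(methoxymethoxy)methyl]-10,10-dimethyl-5-[2-(2-methyl-1,3-dioxolan-2-yl)ethyl]-2-oxaspiro[5.5]undecane-3,7-dione
Product: 19 (5R,6S,11R)-11-[(methoxymethoxy)methyl]-10,10-dimethyl-5-[2-(2-methyl-1,3-dioxolan-2-yl)ethyl]-2-oxaspiro[5.5]undec-8-ene-3,7-dione
Conditions: IBX (2.5 equiv), DMSO/PhF (1:2), 70 °C
Reagents that add atoms: none
Why: IBX dehydrogenation of a ketone through its enol can only introduce the C2–C3 double bond because C10 is quaternary, and the resulting enone leaves ring A without any enolizable hydrogen.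

Step 9
Reactants: 19 (5R,6S,11R)-11-[(methoxymethoxy)methyl]-10,10-dimethyl-5-[2-(2-methyl-1,3-dioxolan-2-yl)ethyl]-2-oxaspiro[5.5]undec-8-ene-3,7-dione; 20 N-methoxy-N-methylpropanamide
Product: 21 (5R,6S,11R)-11-[(methoxymethoxy)methyl]-10,10-dimethyl-5-[2-(2-methyl-1,3-dioxolan-2-yl)ethyl]-4-propanoyl-2-oxaspiro[5.5]undec-8-ene-3,7-dione (C4 epimers and enol)
Conditions: LiN(SiMe3)2 (1.15 equiv), THF, −78 °C; then 20, −78 → −20 °C; aq. NH4Cl
Reagents that add atoms: N-methoxy-N-methylpropanamide (20), CCC(=O)N(C)OC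
Why: Claisen-type C-acylation of the lactone lithium enolate with a Weinreb amide, whose chelated tetrahedral adduct prevents further reaction; C8 is the only acidic position, and its configuration is irrelevant because it is enolized again in step 11.

Step 10
Reactants: 21 (5R,6S,11R)-11-[(methoxymethoxy)methyl]-10,10-dimethyl-5-[2-(2-methyl-1,3-dioxolan-2-yl)ethyl]-4-propanoyl-2-oxaspiro[5.5]undec-8-ene-3,7-dione
Product: 22 (5R,6S,11R)-11-[(methoxymethoxy)methyl]-10,10-dimethyl-5-(3-oxobutyl)-4-propanoyl-2-oxaspiro[5.5]undec-8-ene-3,7-dione (C4 epimers and enol)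
Conditions: 1 M aq. HCl, THF, rt
Reagents that add atoms: water, O
Why: Mild aqueous acid hydrolysis of the dioxolane (acetal cleavage) releases the C13 methyl ketone while the MOM ether, the lactone and the enone survive.

Step 11
Reactants: 22 (5R,6S,11R)-11-[(methoxymethoxy)methyl]-10,10-dimethyl-5-(3-oxobutyl)-4-propanoyl-2-oxaspiro[5.5]undec-8-ene-3,7-dione
Product: 25 (5R,8S,9S,10S,13S,16R)-13-hydroxy-6-(methoxymethoxy)-1,15-dioxo-6,7-seco-ent-kaur-2-en-7,20-olide, via iodomethyl ketone 23 (not isolated), via tricyclic 1,4-diketone 24 (not isolated)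
Conditions: LiN(iPr)2 (2.15 equiv), THF, −78 °C; I2 (1.0 equiv), −78 → −20 °C; then LiN(SiMe3)2 (1.2 equiv), −78 → −45 °C; AcOH, −78 °C
Reagents that add atoms: none
Why: LiN(iPr)2 first removes the C8 proton between the lactone and ketone carbonyls and then, kinetically, a methyl proton at C14; iodine converts the ketone enolate into iodomethyl ketone 23 (an iodide formed at C8 passes its iodine on to the ketone enolate), and the stabilized C8 enolate displaces iodide in a 6-exo-tet SN2 closure that forms C8–C14 and ring C, the closest known reaction type being the intramolecular oxidative coupling of a ketone enolate with a 1,3-dicarbonyl enolate. LiN(SiMe3)2 then enolizes the ethyl ketone of 24 reversibly, and the C16 enolate adds to the C13 carbonyl in an intramolecular aldol reaction (5-(enolendo)-exo-trig, possible because the C8 acyl group can sit axial on ring C, 1,3 to the C13 carbonyl), which closes ring D as the bicyclo[3.2.1]octane ketol. C8 is controlled by the tether from C9, since a four-atom chain on the neighbouring carbon can reach the enolate only perpendicular to its plane and on its own face, which gives the cis ring fusion with C14 syn to C11. C13 follows from the bridge, and C16 from the (Z)-enolate that the quaternary C8 enforces, reacting through the transition state with the enolate on the C14 side of ring C, which places the methyl group syn to C12 and the hydrogen exo. The step needs site selectivity, secured in the first stage by kinetic deprotonation of the methyl group at −78 °C and in the second by the fact that only the C16 enolate has an unstrained carbonyl partner while the ring C enolates revert by proton exchange, and it needs kinetic control at C16, secured by low temperature and an acidic quench at −78 °C. Ring A has no enolizable hydrogen, its carbonyl lies trans to the C8 acyl group across the lactone ring so that the C16 enolate cannot reach it, and addition of a ring C enolate to this conjugated, hindered carbonyl is reversible.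

Step 12
Reactants: 25 (5R,8S,9S,10S,13S,16R)-13-hydroxy-6-(methoxymethoxy)-1,15-dioxo-6,7-seco-ent-kaur-2-en-7,20-olide
Product: 26 (5R,8S,9S,10S,13S,16R)-6,13-dihydroxy-1,15-dioxo-6,7-seco-ent-kaur-2-en-7,20-olide (CNP0533761.1)
Conditions: Me2BBr (3 equiv), CH2Cl2, −78 °C; then aq. NaHCO3, THF
Reagents that add atoms: none
Why: Cleavage of the MOM ether with dimethylboron bromide at −78 °C (bromide-assisted acetal cleavage, hydrolysis on work-up) is non-basic and cold, so that the β-ketol, the C16 stereocentre, the enone and the lactone are not disturbed.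

**Compound list**
1 | hex-5-en-2-one | CC(=O)CCC=C | starting material
2 | ethane-1,2-diol | OCCO | starting material
3 | 2-(but-3-en-1-yl)-2-methyl-1,3-dioxolane | CC1(CCC=C)OCCO1 | intermediate
4 | (E)-but-2-enal | C/C=C/C=O | starting material
5 | (E)-5-(2-methyl-1,3-dioxolan-2-yl)pent-2-enal | CC1(CC/C=C/C=O)OCCO1 | intermediate
6 | 4,4-dimethylcyclohexane-1,3-dione | CC1(C)CCC(=O)CC1=O | starting material
7 | ethanol | CCO | starting material
8 | 3-ethoxy-6,6-dimethylcyclohex-2-en-1-one | CCOC1=CC(=O)C(C)(C)CC1 | intermediate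
9 | tributyl[(methoxymethoxy)methyl]stannane | CCCC[Sn](CCCC)(CCCC)COCOC | starting material
10 | 3-ethoxy-1-[(methoxymethoxy)methyl]-6,6-dimethylcyclohex-2-en-1-ol (racemic, present as its lithium alkoxide; not isolated) | CCOC1=CC(O)(COCOC)C(C)(C)CC1 | intermediate
11 | 3-[(methoxymethoxy)methyl]-4,4-dimethylcyclohex-2-en-1-one | COCOCC1=CC(=O)CCC1(C)C | intermediate
12 | 2,2,2-trifluoroethyl formate | O=COCC(F)(F)F | starting material
13 | diethoxy{[(3S)-3-[(methoxymethoxy)methyl]-4,4-dimethylcyclohex-1-en-1-yl]oxy}methylsilane (not isolated) | COCOC[C@H]1C=C(O[Si](C)(OCC)OCC)CCC1(C)C | intermediate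
14 | (3R)-2-(hydroxymethylidene)-3-[(methoxymethoxy)methyl]-4,4-dimethylcyclohexan-1-one | OC=C1C(=O)CCC(C)(C)[C@H]1COCOC | intermediate
15 | (1S,2R)-2-[(methoxymethoxy)methyl]-3,3-dimethyl-1-[(3R)-5-(2-methyl-1,3-dioxolan-2-yl)-1-oxopentan-3-yl]-6-oxocyclohexane-1-carbaldehyde (not isolated) | O=CC[C@@H](CCC1(C)OCCO1)[C@]1(C=O)C(=O)CCC(C)(C)[C@H]1COCOC | intermediate
16 | (2S,3R)-2-(hydroxymethyl)-2-[(3R)-1-hydroxy-5-(2-methyl-1,3-dioxolan-2-yl)pentan-3-yl]-3-[(methoxymethoxy)methyl]-4,4-dimethylcyclohexan-1-one | OCC[C@@H](CCC1(C)OCCO1)[C@]1(CO)C(=O)CCC(C)(C)[C@H]1COCOC | intermediate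
17 | (5R,6S,11R)-3-hydroxy-11-[(methoxymethoxy)methyl]-10,10-dimethyl-5-[2-(2-methyl-1,3-dioxolan-2-yl)ethyl]-2-oxaspiro[5.5]undecan-7-one (anomers; not isolated) | OC1C[C@@H](CCC2(C)OCCO2)[C@]2(CO1)C(=O)CCC(C)(C)[C@H]2COCOC | intermediate
18 | (5R,6S,11R)-11-[(methoxymethoxy)methyl]-10,10-dimethyl-5-[2-(2-methyl-1,3-dioxolan-2-yl)ethyl]-2-oxaspiro[5.5]undecane-3,7-dione | O=C1C[C@@H](CCC2(C)OCCO2)[C@]2(CO1)C(=O)CCC(C)(C)[C@H]2COCOC | intermediate
19 | (5R,6S,11R)-11-[(methoxymethoxy)methyl]-10,10-dimethyl-5-[2-(2-methyl-1,3-dioxolan-2-yl)ethyl]-2-oxaspiro[5.5]undec-8-ene-3,7-dione | O=C1C[C@@H](CCC2(C)OCCO2)[C@]2(CO1)C(=O)C=CC(C)(C)[C@H]2COCOC | intermediate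
20 | N-methoxy-N-methylpropanamide | CCC(=O)N(C)OC | starting material
21 | (5R,6S,11R)-11-[(methoxymethoxy)methyl]-10,10-dimethyl-5-[2-(2-methyl-1,3-dioxolan-2-yl)ethyl]-4-propanoyl-2-oxaspiro[5.5]undec-8-ene-3,7-dione (C4 epimers and enol) | CCC(=O)C1C(=O)OC[C@]2(C(=O)C=CC(C)(C)[C@H]2COCOC)[C@@H]1CCC1(C)OCCO1 | intermediate
22 | (5R,6S,11R)-11-[(methoxymethoxy)methyl]-10,10-dimethyl-5-(3-oxobutyl)-4-propanoyl-2-oxaspiro[5.5]undec-8-ene-3,7-dione (C4 epimers and enol) | CCC(=O)C1C(=O)OC[C@]2(C(=O)C=CC(C)(C)[C@H]2COCOC)[C@@H]1CCC(C)=O | intermediate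
23 | (5R,6S,11R)-5-(4-iodo-3-oxobutyl)-11-[(methoxymethoxy)methyl]-10,10-dimethyl-4-propanoyl-2-oxaspiro[5.5]undec-8-ene-3,7-dione (present as its C4 lithium enolate; not isolated) | CCC(=O)C1C(=O)OC[C@]2(C(=O)C=CC(C)(C)[C@H]2COCOC)[C@@H]1CCC(=O)CI | intermediate
24 | (5R,8S,9S,10S)-6-(methoxymethoxy)-1,13,15-trioxo-6,7:13,16-diseco-ent-kaur-2-en-7,20-olide (ring C cis-fused to the lactone; not isolated) | CCC(=O)[C@]12CC(=O)CC[C@H]1[C@]1(COC2=O)C(=O)C=CC(C)(C)[C@H]1COCOC | intermediate
25 | (5R,8S,9S,10S,13S,16R)-13-hydroxy-6-(methoxymethoxy)-1,15-dioxo-6,7-seco-ent-kaur-2-en-7,20-olide | C[C@H]1C(=O)[C@]23C[C@@]1(O)CC[C@H]2[C@]1(COC3=O)C(=O)C=CC(C)(C)[C@H]1COCOC | intermediate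
26 | (5R,8S,9S,10S,13S,16R)-6,13-dihydroxy-1,15-dioxo-6,7-seco-ent-kaur-2-en-7,20-olide (CNP0533761.1) | C[C@H]1C(=O)[C@]23C[C@@]1(O)CC[C@H]2[C@]1(COC3=O)C(=O)C=CC(C)(C)[C@H]1CO | target

**Step count and risks**
Total steps: 12. Longest linear sequence: 10 steps (6 → 26, steps 3–12).

Step 11 is the most likely to fail. The second enolization may not be regioselective (deprotonation at C12 leads to a five-membered ring), iodination may occur without ring closure, and the C16 configuration may erode through enolate equilibration or retro-aldol cleavage during the aldol stage. The fallback sets out from 22 and separates the events. LiN(iPr)2 (2.2 equiv) and Me3SiCl at −78 °C give the bis(trimethylsilyl enol ether) (5S,6S,11R)-11-[(methoxymethoxy)methyl]-10,10-dimethyl-4-[1-(trimethylsilyloxy)propylidene]-5-[3-(trimethylsilyloxy)but-3-en-1-yl]-2-oxaspiro[5.5]undec-8-ene-3,7-dione F1. NBS at −78 °C brominates only the electron-rich ketone enol silane and gives the bromomethyl ketone (5S,6S,11R)-5-(4-bromo-3-oxobutyl)-11-[(methoxymethoxy)methyl]-10,10-dimethyl-4-[1-(trimethylsilyloxy)propylidene]-2-oxaspiro[5.5]undec-8-ene-3,7-dione F2, in which C8 is still masked. CsF in MeCN then frees the C8 enolate for the ring C alkylation, and 24 is isolated. A separate aldol closure (LiN(SiMe3)2, THF, −78 °C, cold acidic quench) comes back to the route at 25.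

Step 6 is the second risk. Bond formation at the congested C10 may be slow, facial discrimination may be poor if the catalyst's preference at C9 opposes the substrate's preference at C10, and the formyl group may be lost by amine attack. The fallback sets out from 14 and sets C9 on a ring instead. Conjugate addition of 14 to methyl propiolate (Et3N cat., CH2Cl2) gives methyl (E)-3-[(1S,2R)-1-formyl-2-[(methoxymethoxy)methyl]-3,3-dimethyl-6-oxocyclohexyl]prop-2-enoate F3. NaBH4 at −78 °C reduces the aldehyde to methyl (E)-3-[(1S,2R)-1-(hydroxymethyl)-2-[(methoxymethoxy)methyl]-3,3-dimethyl-6-oxocyclohexyl]prop-2-enoate F4. Photochemical E/Z isomerization (300 nm, then TsOH cat.) lets the Z ester lactonize to (6S,11R)-11-[(methoxymethoxy)methyl]-10,10-dimethyl-2-oxaspiro[5.5]undec-4-ene-3,7-dione F5. 2-(2-Bromoethyl)-2-methyl-1,3-dioxolane and Mg give [2-(2-methyl-1,3-dioxolan-2-yl)ethyl]magnesium bromide F6, which adds in the presence of CuBr·SMe2 and Me3SiCl to C9 of F5 anti to the C5 arm of ring A. This comes back to the route at 18.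

Step 5 is the third risk. Hydride delivery to a β-carbon flanked by a quaternary centre may be slow or may discriminate the enone faces poorly. The fallback sets out from 11 and moves the source of absolute configuration to step 6. The phosphine complex [(Ph3P)CuH]6 (5 mol %) with (EtO)2MeSiH gives the racemic enol silane diethoxy{[3-[(methoxymethoxy)methyl]-4,4-dimethylcyclohex-1-en-1-yl]oxy}methylsilane F7. MeLi and then 12 give racemic 2-(hydroxymethylidene)-3-[(methoxymethoxy)methyl]-4,4-dimethylcyclohexan-1-one F8. Under the conditions of step 6 the (S)-catalyst fixes C9 in both enantiomers, so the (3S)-enantiomer passes through the dialdehyde (1R,2S)-2-[(methoxymethoxy)methyl]-3,3-dimethyl-1-[(3R)-5-(2-methyl-1,3-dioxolan-2-yl)-1-oxopentan-3-yl]-6-oxocyclohexane-1-carbaldehyde F9 to the diastereomeric diol (2R,3S)-2-(hydroxymethyl)-2-[(3R)-1-hydroxy-5-(2-methyl-1,3-dioxolan-2-yl)pentan-3-yl]-3-[(methoxymethoxy)methyl]-4,4-dimethylcyclohexan-1-one F10. F10 is removed by chromatography, and the route is rejoined at 16.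

**Further compounds**
F1 | step 11 | (5S,6S,11R)-11-[(methoxymethoxy)methyl]-10,10-dimethyl-4-[1-(trimethylsilyloxy)propylidene]-5-[3-(trimethylsilyloxy)but-3-en-1-yl]-2-oxaspiro[5.5]undec-8-ene-3,7-dione | CCC(O[Si](C)(C)C)=C1C(=O)OC[C@]2(C(=O)C=CC(C)(C)[C@H]2COCOC)[C@@H]1CCC(=C)O[Si](C)(C)C
F2 | step 11 | (5S,6S,11R)-5-(4-bromo-3-oxobutyl)-11-[(methoxymethoxy)methyl]-10,10-dimethyl-4-[1-(trimethylsilyloxy)propylidene]-2-oxaspiro[5.5]undec-8-ene-3,7-dione | CCC(O[Si](C)(C)C)=C1C(=O)OC[C@]2(C(=O)C=CC(C)(C)[C@H]2COCOC)[C@@H]1CCC(=O)CBr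
F3 | step 6 | methyl (E)-3-[(1S,2R)-1-formyl-2-[(methoxymethoxy)methyl]-3,3-dimethyl-6-oxocyclohexyl]prop-2-enoate | COC(=O)/C=C/[C@]1(C=O)C(=O)CCC(C)(C)[C@H]1COCOC
F4 | step 6 | methyl (E)-3-[(1S,2R)-1-(hydroxymethyl)-2-[(methoxymethoxy)methyl]-3,3-dimethyl-6-oxocyclohexyl]prop-2-enoate | COC(=O)/C=C/[C@]1(CO)C(=O)CCC(C)(C)[C@H]1COCOC
F5 | step 6 | (6S,11R)-11-[(methoxymethoxy)methyl]-10,10-dimethyl-2-oxaspiro[5.5]undec-4-ene-3,7-dione | O=C1C=C[C@]2(CO1)C(=O)CCC(C)(C)[C@H]2COCOC
F6 | step 6 | [2-(2-methyl-1,3-dioxolan-2-yl)ethyl]magnesium bromide | CC1(CC[Mg]Br)OCCO1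
F7 | step 5 | diethoxy{[3-[(methoxymethoxy)methyl]-4,4-dimethylcyclohex-1-en-1-yl]oxy}methylsilane (racemic) | COCOCC1C=C(O[Si](C)(OCC)OCC)CCC1(C)C
F8 | step 5 | 2-(hydroxymethylidene)-3-[(methoxymethoxy)methyl]-4,4-dimethylcyclohexan-1-one (racemic) | OC=C1C(=O)CCC(C)(C)C1COCOC
F9 | step 5 | (1R,2S)-2-[(methoxymethoxy)methyl]-3,3-dimethyl-1-[(3R)-5-(2-methyl-1,3-dioxolan-2-yl)-1-oxopentan-3-yl]-6-oxocyclohexane-1-carbaldehyde | O=CC[C@@H](CCC1(C)OCCO1)[C@@]1(C=O)C(=O)CCC(C)(C)[C@@H]1COCOC
F10 | step 5 | (2R,3S)-2-(hydroxymethyl)-2-[(3R)-1-hydroxy-5-(2-methyl-1,3-dioxolan-2-yl)pentan-3-yl]-3-[(methoxymethoxy)methyl]-4,4-dimethylcyclohexan-1-one | OCC[C@@H](CCC1(C)OCCO1)[C@@]1(CO)C(=O)CCC(C)(C)[C@@H]1COCOC
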